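The retrosynthesis first masks the C1 ketone and the C4 aldehyde of the indenone core as dioxolanes. It then cuts C3a-C4 and C7-C8 in each guaiazulen-3-yl group, four bonds in all, which opens both seven-membered rings.
The enabling feature lies in each seven-membered ring. C4 (CH3) and C7 (isopropyl) are the two ends of the run C4-C5-C6-C7, which is a 2,5-dialkylthiophene dioxide less SO2. C8, C8a, C3a and the five-membered ring (1-CH3, core at C3) make up a 6-aminofulvene, and its only ring CH next to C8a is C3a.
The later cuts are C8-C8a (amide acetal carbon), both core-azulene C3 bonds (core C2/C6 carbanions plus 3-methylcyclopentenone), C4-CHO (CO), and C1-C7a with C3-C3a (crotonoyl chloride plus 4-bromotoluene). The sulfone comes from 2-methylthiophene and acetone.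
In the forward direction the benzene ring is bought and the core five-membered ring closes in step 2. The two bought cyclopentene rings are attached in step 7, and both seven-membered rings close together in step 13.
The target has no stereocentre. The sp3 centres made on the way (C3 of the indanones, the carbinols, the cycloadducts) are uncontrolled and are all erased.

Key step: step 13

Assumption: the target SMILES carries no axial descriptor, so the two hindered azulenyl-core axes are not controlled; transient sp3 centres are racemic or mixed and are drawn flat.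

Step 1
Reactants: 1 4-bromotoluene; 2 (E)-but-2-enoyl chloride
Product: 3 (E)-1-(5-bromo-2-methylphenyl)but-2-en-1-one
Conditions: AlCl3 (1.2 equiv), CH2Cl2, 0 °C to rt
Reagents that add atoms: none
Why: Friedel-Crafts acylation, in which the acylium ion should enter ortho to the methyl group (the stronger director, its para position blocked by bromine) and the deactivated aryl ketone should not react further.

Step 2
Reactants: 3 (E)-1-(5-bromo-2-methylphenyl)but-2-en-1-one
Product: 4 4-bromo-3,7-dimethyl-2,3-dihydro-1H-inden-1-one (racemic)
Conditions: TfOH (5 equiv), 1,2-dichloroethane, 80 °C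
Reagents that add atoms: none
Why: Nazarov-type superacid cyclisation of an aryl vinyl ketone, in which the protonated enone can close only onto the single free ortho carbon, placing Br at C4 and CH3 at C7; C3 forms racemic and is flattened in step 5.

Step 3
Reactants: 4 4-bromo-3,7-dimethyl-2,3-dihydro-1H-inden-1-one
Product: 5 3,7-dimethyl-1-oxo-2,3-dihydro-1H-indene-4-carbaldehyde (racemic)
Conditions: Pd(OAc)2 (1 mol %), P(1-Ad)2(n-Bu) (3 mol %), TMEDA (1 equiv), CO/H2 (1:1, 5 bar), toluene, 100 °C
Reagents that add atoms: carbon monoxide, [C-]#[O+]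
Why: Palladium-catalysed reductive carbonylation (formylation) of an aryl bromide by oxidative addition, CO insertion and hydrogenolysis of the acylpalladium species, under conditions that leave an aryl ketone untouched.

Step 4
Reactants: 5 3,7-dimethyl-1-oxo-2,3-dihydro-1H-indene-4-carbaldehyde
Product: 6 6-bromo-3,7-dimethyl-1-oxo-2,3-dihydro-1H-indene-4-carbaldehyde (racemic)
Conditions: Br2 (1.1 equiv), AlCl3 (3.5 equiv), 1,2-dichloroethane, 0 to 40 °C
Reagents that add atoms: bromine, BrBr
Why: Electrophilic aromatic bromination under swamping-catalyst conditions, where both carbonyl groups are tied up by AlCl3 so that enolisation is shut off, and C6 is the one position ortho to 7-CH3, para to the C3a alkyl branch and meta to both acyl groups.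

Step 5
Reactants: 6 6-bromo-3,7-dimethyl-1-oxo-2,3-dihydro-1H-indene-4-carbaldehyde
Product: 8 2,6-dibromo-3,7-dimethyl-1-oxo-1H-indene-4-carbaldehyde, via 2,2,6-tribromo keto aldehyde 7 (not isolated)
Conditions: Br2 (2.2 equiv), cat. HBr, AcOH, 25 to 50 °C; evaporate; DBU (1.3 equiv), CH2Cl2, 0 °C
Reagents that add atoms: bromine, BrBr
Why: Acid-catalysed alpha,alpha-dibromination at the only enolisable carbon followed by dehydrobromination (C3-H is benzylic and anti to one C2-Br), the standard passage from a ketone to an alpha-bromoenone, which also removes the C3 stereocentre.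

Step 6
Reactants: 8 2,6-dibromo-3,7-dimethyl-1-oxo-1H-indene-4-carbaldehyde
Product: 9 2,6-dibromo-4-(1,3-dioxolan-2-yl)-3,7-dimethylspiro[indene-1,2'-[1,3]dioxolane]
Conditions: TMSOCH2CH2OTMS (4 equiv), TMSOTf (10 mol %), CH2Cl2, -78 °C to rt
Reagents that add atoms: 1,2-bis(trimethylsilyloxy)ethane, C[Si](C)(C)OCCO[Si](C)(C)C
Why: TMSOTf-catalysed acetalisation with the bis-silyl glycol ether (Noyori acetalisation), driven by formation of the disiloxane, should convert the aldehyde and the alpha-bromoenone carbonyl without moving the C2=C3 bond, as is known for 2-bromocycloalkenones and fluorenone-type ketones.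

Step 7
Reactants: 9 2,6-dibromo-4-(1,3-dioxolan-2-yl)-3,7-dimethylspiro[indene-1,2'-[1,3]dioxolane]; 10 3-methylcyclopent-2-en-1-one
Product: 13 1,1'-[4-(1,3-dioxolan-2-yl)-3,7-dimethylspiro[indene-1,2'-[1,3]dioxolane]-2,6-diyl]bis(3-methylcyclopent-2-en-1-ol) (diastereomer mixture), via dilithio species 11 (not isolated), via bis(dichlorocerio) species 12 (not isolated)
Conditions: t-BuLi (4.2 equiv), THF, -78 °C; anhydrous CeCl3 (2.5 equiv), -78 °C; 10 (3 equiv), -78 to 0 °C; sat. aq NH4Cl
Reagents that add atoms: none
Why: Double bromine-lithium exchange (the 2-lithio enone ketal is the classical alpha-ketovinyl anion equivalent and cannot expel alkoxide, since that would need a cyclic allene), transmetalation to the weakly basic organocerium and 1,2-addition to the enolisable enone; the two carbinol centres form without control and vanish in step 8.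

Step 8
Reactants: 13 the bis(3-methylcyclopent-2-en-1-ol)
Product: 14 4-(1,3-dioxolan-2-yl)-3,7-dimethyl-2,6-bis(4-methylcyclopenta-1,4-dien-1-yl)spiro[indene-1,2'-[1,3]dioxolane] (drawn as one of the interconverting diene tautomers)
Conditions: p-TsOH·H2O (2 mol %), 4 Å MS, CH2Cl2, 0 °C
Reagents that add atoms: none
Why: E1 dehydration of a tertiary, doubly allylic alcohol through a strongly stabilised allyl cation should be fast enough with a trace of acid over sieves for both dioxolanes to survive, and all diene tautomers (1,5-hydrogen shifts) lead to the same cyclopentadienide.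

Step 9
Reactants: 14 the bis(methylcyclopentadienyl) bis-acetal; 15 N,N-dimethylformamide dimethyl acetal
Product: 16 4-(1,3-dioxolan-2-yl)-2,6-bis{(3E)-3-[(dimethylamino)methylidene]-4-methylcyclopenta-1,4-dien-1-yl}-3,7-dimethylspiro[indene-1,2'-[1,3]dioxolane]
Conditions: 15 (6 equiv), toluene, 70 °C, Ar
Reagents that add atoms: none
Why: Condensation of a CH-acidic cyclopentadiene with an amide acetal is the standard entry to 6-(dimethylamino)fulvenes; of the three free ring positions the one between C-CH3 and CH, remote from the twisted ortho-substituted core, is the least hindered, and NMe2 should settle on the side of the ring CH (E).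

Step 10
Reactants: 17 2-methylthiophene; 18 acetone
Product: 20 2-(5-methylthiophen-2-yl)propan-2-ol, via 5-methyl-2-thienyllithium 19 (not isolated)
Conditions: n-BuLi (1.05 equiv), THF, -78 to 0 °C; 18, -78 °C to rt; sat. aq NH4Cl
Reagents that add atoms: none
Why: Alpha-lithiation of the thiophene at its free C5 followed by 1,2-addition to acetone.

Step 11
Reactants: 20 2-(5-methylthiophen-2-yl)propan-2-ol
Product: 21 2-isopropyl-5-methylthiophene
Conditions: Et3SiH (2 equiv), TFA (5 equiv), CH2Cl2, 0 °C to rt
Reagents that add atoms: none
Why: In this ionic hydrogenation TFA ionises the tertiary thienylic alcohol and the silane delivers hydride to the cation, which avoids the regioisomer problem of a direct Friedel-Crafts alkylation.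

Step 12
Reactants: 21 2-isopropyl-5-methylthiophene
Product: 22 2-isopropyl-5-methylthiophene 1,1-dioxide
Conditions: mCPBA (2.5 equiv), CH2Cl2, 0 °C to rt
Reagents that add atoms: mCPBA, O=C(OO)c1cccc(Cl)c1
Why: Peracid oxidation of an electron-rich 2,5-dialkylthiophene through the sulfoxide to the 1,1-dioxide, whose two alpha-alkyl groups slow the self-dimerisation typical of less substituted thiophene dioxides.

Step 13
Reactants: 16 the bis(6-dimethylaminofulvene) bis-acetal; 22 2-isopropyl-5-methylthiophene 1,1-dioxide (two equivalents consumed)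
Product: 25 4-(1,3-dioxolan-2-yl)-2,6-bis(7-isopropyl-1,4-dimethylazulen-3-yl)-3,7-dimethylspiro[indene-1,2'-[1,3]dioxolane], via bis(sulfone-bridged) cycloadduct 23 (not isolated), via bis(8-dimethylamino-3a,8-dihydroazulene) 24 (not isolated)
Conditions: 22 (4 equiv), pyridine, 100 °C, sealed tube, Ar
Reagents that add atoms: none
Why: Each 6-aminofulvene reacts as a 6π component through its exocyclic CH(NMe2) carbon (future C8) and the neighbouring ring CH (future C3a), and the sulfone reacts as a 4π diene through C2 and C5, in a donor-acceptor (6+4) cycloaddition that is asynchronous, with the enamine-like ring carbon bonding first. The bridged sulfolene units of 23 lose SO2 cheletropically to give 24, and base-assisted loss of dimethylamine through the cyclopentadienide (E1cB) aromatises each bicycle. The closest known reaction type is the azulene synthesis from 6-(dialkylamino)fulvenes and thiophene 1,1-dioxides, 2,5-dialkyl sulfones included, run here at two separate sites of one molecule. Each seven-membered ring closes by an intermolecular two-bond annulation, C3a-C4 leading and C7-C8 completing the ring, and the sp3 centres made on the way are uncontrolled and all vanish, so no stereocentre has to be set. Site selectivity on the fulvene is structural, because the other ring carbon next to C8a carries the 1-methyl group and has no hydrogen to lose, and the trisubstituted ring double bonds disfavour the competing (4+2) mode. The selectivity that is needed is the orientation of the unsymmetrical sulfone: the crowded ring carbon next to the core should choose the methyl-bearing terminus and leave the isopropyl-bearing alpha-sulfonyl carbon to close on the open exocyclic CH, while excess 22 and a basic solvent that binds SO2 should keep both sites converting and the acetals intact.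

Step 14
Reactants: 25 the bis(guaiazulen-3-yl) bis-acetal
Product: 26 2,6-bis(7-isopropyl-1,4-dimethylazulen-3-yl)-3,7-dimethyl-1-oxo-1H-indene-4-carbaldehyde (CNP0222726.0)
Conditions: 2 M aq HCl, THF, rt
Reagents that add atoms: water, O
Why: Acid-catalysed hydrolysis should open both dioxolanes in one operation, and since azulene positions 1 and 3 are both substituted the liberated aldehyde finds no nucleophilic azulene carbon to condense with.

Compound list
1 | 4-bromotoluene | Cc1ccc(Br)cc1 | starting material
2 | (E)-but-2-enoyl chloride | C/C=C/C(=O)Cl | starting material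
3 | (E)-1-(5-bromo-2-methylphenyl)but-2-en-1-one | C/C=C/C(=O)c1cc(Br)ccc1C | intermediate
4 | 4-bromo-3,7-dimethyl-2,3-dihydro-1H-inden-1-one (racemic) | CC1CC(=O)c2c(C)ccc(Br)c21 | intermediate
5 | 3,7-dimethyl-1-oxo-2,3-dihydro-1H-indene-4-carbaldehyde (racemic) | CC1CC(=O)c2c(C)ccc(C=O)c21 | intermediate
6 | 6-bromo-3,7-dimethyl-1-oxo-2,3-dihydro-1H-indene-4-carbaldehyde (racemic) | CC1CC(=O)c2c(C)c(Br)cc(C=O)c21 | intermediate
7 | 2,2,6-tribromo-3,7-dimethyl-1-oxo-2,3-dihydro-1H-indene-4-carbaldehyde (racemic, not isolated) | CC1C(Br)(Br)C(=O)c2c(C)c(Br)cc(C=O)c21 | intermediate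
8 | 2,6-dibromo-3,7-dimethyl-1-oxo-1H-indene-4-carbaldehyde | CC1=C(Br)C(=O)c2c(C)c(Br)cc(C=O)c21 | intermediate
9 | 2,6-dibromo-4-(1,3-dioxolan-2-yl)-3,7-dimethylspiro[indene-1,2'-[1,3]dioxolane] | CC1=C(Br)C3(OCCO3)c2c(C)c(Br)cc(C3OCCO3)c21 | intermediate
10 | 3-methylcyclopent-2-en-1-one | CC1=CC(=O)CC1 | starting material
11 | 2,6-dilithio derivative of the core bis-acetal (not isolated) | CC1=C([Li])C3(OCCO3)c2c(C)c([Li])cc(C3OCCO3)c21 | intermediate
12 | 2,6-bis(dichlorocerio) derivative of the core bis-acetal (not isolated) | CC1=C([Ce](Cl)Cl)C3(OCCO3)c2c(C)c([Ce](Cl)Cl)cc(C3OCCO3)c21 | intermediate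
13 | core bis-acetal bearing 1-hydroxy-3-methylcyclopent-2-en-1-yl groups at C2 and C6 (diastereomer mixture) | CC1=C(C3(O)C=C(C)CC3)C4(OCCO4)c2c(C)c(C3(O)C=C(C)CC3)cc(C3OCCO3)c21 | intermediate
14 | core bis-acetal bearing 4-methylcyclopenta-1,4-dien-1-yl groups at C2 and C6 (one tautomer drawn) | CC1=C(C3=CCC(C)=C3)C4(OCCO4)c2c(C)c(C3=CCC(C)=C3)cc(C3OCCO3)c21 | intermediate
15 | N,N-dimethylformamide dimethyl acetal | COC(OC)N(C)C | starting material
16 | core bis-acetal bearing (3E)-3-[(dimethylamino)methylidene]-4-methylcyclopenta-1,4-dien-1-yl groups at C2 and C6 | CC1=C(C3=C/C(=C\N(C)C)C(C)=C3)C3(OCCO3)c2c(C)c(C3=C/C(=C\N(C)C)C(C)=C3)cc(C3OCCO3)c21 | intermediate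
17 | 2-methylthiophene | Cc1cccs1 | starting material
18 | acetone | CC(C)=O | starting material
19 | 5-methyl-2-thienyllithium (not isolated) | Cc1ccc([Li])s1 | intermediate
20 | 2-(5-methylthiophen-2-yl)propan-2-ol | Cc1ccc(C(C)(C)O)s1 | intermediate
21 | 2-isopropyl-5-methylthiophene | Cc1ccc(C(C)C)s1 | intermediate
22 | 2-isopropyl-5-methylthiophene 1,1-dioxide | CC1=CC=C(C(C)C)S1(=O)=O | intermediate
23 | twofold (6+4) cycloadduct, SO2 bridging future C4 and C7 of each unit (stereoisomer mixture, not isolated) | CC1=C(C4=CC(C)=C5C4C6(C)C=CC(C(C)C)(C5N(C)C)S6(=O)=O)C3(OCCO3)c2c(C)c(C4=CC(C)=C5C4C6(C)C=CC(C(C)C)(C5N(C)C)S6(=O)=O)cc(C3OCCO3)c21 | intermediate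
24 | twofold 8-dimethylamino-3a,8-dihydroazulene after loss of SO2 (stereoisomer mixture, not isolated) | CC1=C(C4=CC(C)=C5C4C(C)=CC=C(C(C)C)C5N(C)C)C3(OCCO3)c2c(C)c(C4=CC(C)=C5C4C(C)=CC=C(C(C)C)C5N(C)C)cc(C3OCCO3)c21 | intermediate
25 | C1 ethylene ketal and C4 ethylene acetal of the target | CC1=C(c2cc(C)c3cc(C(C)C)ccc(C)c2-3)C3(OCCO3)c2c(C)c(-c3cc(C)c4cc(C(C)C)ccc(C)c3-4)cc(C3OCCO3)c21 | intermediate
26 | 2,6-bis(7-isopropyl-1,4-dimethylazulen-3-yl)-3,7-dimethyl-1-oxo-1H-indene-4-carbaldehyde | CC1=C(c2cc(C)c3cc(C(C)C)ccc(C)c2-3)C(=O)c2c(C)c(-c3cc(C)c4cc(C(C)C)ccc(C)c3-4)cc(C=O)c21 | target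

Total step count: 14. Longest linear sequence: 11 (steps 1 to 9, 13 and 14); the sulfone branch (steps 10 to 12) joins at step 13.

Steps most likely to fail

Step 13. Bond formation at the ring carbon next to the bulky core may be slow. Orientation control of the unsymmetrical sulfone may be incomplete at either of the two sites. Thermal self-dimerisation of the sulfone may also outrun the second annulation. The fallback sets out from 9 and attaches both azulenes ready-made. It is a twofold palladium-catalysed direct C-H arylation of commercial guaiazulene (Cc1ccc2c(C)ccc(C(C)C)cc1-2) at its nucleophilic C3 by the vinyl and the aryl bromide of 9 (Pd(OAc)2, KOAc, DMAc, 130 °C). This should give 25, where it comes back to the route. No compound outside the list is made (entry F0).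

Step 7. The second halogen-metal exchange may stay incomplete. Proton transfer from the allylic and benzylic methyl groups may quench the dianion. The enone may also be enolised rather than attacked at the two hindered carbanion sites. The fallback sets out from 9 and forms the two core-ring bonds by cross-coupling. A double Suzuki-Miyaura coupling with purchasable 3-(4,4,5,5-tetramethyl-1,3,2-dioxaborolan-2-yl)cyclopent-2-en-1-one (PdCl2(dppf), K3PO4, dioxane/H2O, 90 °C) should give the bis(3-oxocyclopent-1-en-1-yl) bis-acetal F1. The small nucleophile MeLi/CeCl3 (THF, -78 °C) then adds 1,2 to give the bis(3-hydroxy-3-methylcyclopent-1-en-1-yl) bis-acetal F2. F2 ionises to the same allyl cations as 13 and, under the conditions of step 8, comes back to the route at 14.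

Step 6. Ketal formation may be sluggish at a carbonyl hemmed in by 7-CH3 and 2-Br, because its oxocarbenium ion has indenyl-cation character. Protection may then stop at the aldehyde, or the glycol may attack in a conjugate sense. The fallback sets out from 6 and protects at the saturated stage. Ethylene glycol, p-TsOH and toluene under Dean-Stark conditions should give the 6-bromoindanone bis-dioxolane F3. Phenyltrimethylammonium tribromide (2.2 equiv, THF, 0 °C to rt) should brominate the ketal twice at C2 to the 2,2,6-tribromo bis-dioxolane F4. KOt-Bu in THF then removes HBr across C2-C3 and comes back to the route at 9.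

Further compounds
F0 | step 13 | none | none
F1 | step 7 | 3,3'-[4-(1,3-dioxolan-2-yl)-3,7-dimethylspiro[indene-1,2'-[1,3]dioxolane]-2,6-diyl]bis(cyclopent-2-en-1-one) | CC1=C(C3=CC(=O)CC3)C4(OCCO4)c2c(C)c(C3=CC(=O)CC3)cc(C3OCCO3)c21
F2 | step 7 | 3,3'-[4-(1,3-dioxolan-2-yl)-3,7-dimethylspiro[indene-1,2'-[1,3]dioxolane]-2,6-diyl]bis(1-methylcyclopent-2-en-1-ol) (diastereomer mixture) | CC1=C(C3=CC(C)(O)CC3)C4(OCCO4)c2c(C)c(C3=CC(C)(O)CC3)cc(C3OCCO3)c21
F3 | step 6 | 6-bromo-4-(1,3-dioxolan-2-yl)-3,7-dimethyl-2,3-dihydrospiro[indene-1,2'-[1,3]dioxolane] (racemic) | CC1CC3(OCCO3)c2c(C)c(Br)cc(C3OCCO3)c21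
F4 | step 6 | 2,2,6-tribromo-4-(1,3-dioxolan-2-yl)-3,7-dimethyl-2,3-dihydrospiro[indene-1,2'-[1,3]dioxolane] (racemic) | CC1C(Br)(Br)C3(OCCO3)c2c(C)c(Br)cc(C3OCCO3)c21
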